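**Retrosynthetic overview**
- Ring A is the enolised 2-acetylcyclohexane-1,3,5-trione: C1 is the ring C=O between acetyl-bearing C2 and bridge-bearing C6, C3 and C5 are the enolised carbonyls, and C4 is the methyl/prenyl quaternary stereocentre. Ring B is the acetyl-prenyl-phloroglucinol. The target is cut at both bonds of the CH2 bridge (Mannich-type) and, within ring A, at C1–C2 and C5–C6.
- Enabling feature: ring A carries oxygen on C1, C3 and C5, so C1 and C5 are acyl carbons and C2 and C6 are carbon acids. C6–C1 is therefore an acetate unit (phenyl acetate). C2–C3–C4–C5 plus the acetyl group is a 3,3-dialkylated triacetic acid lactone, whose enol-lactone ring is at once an activated acyl group (future C5) and a masked β-diketone nucleophile (future C2).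
- C4 bears no hydrogen, so it cannot aromatise or epimerise. It is set beforehand by palladium-catalysed asymmetric C-prenylation of the flat, achiral 4-hydroxy-3,6-dimethylpyran-2-one.
- One flask then joins four components (pyrandione, phenyl acetate, an iminium one-carbon unit, the aromatic half) and makes four C–C bonds around ring A.
- Ring order: ring B is bought as phloroacetophenone and prenylated; the pyranone ring is bought and serves as a temporary ring; ring A is formed last, in the key step, as the pyranone ring opens.

Key step: step 3

Assumption: the trione ring is written throughout in the tautomer of the given structure, and the CIP descriptors quoted refer to that tautomer. The spatial arrangement at the quaternary carbon is the same in 6, 9–13 and 14, although the descriptor changes between S and R with the substituents.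
Assumption: 4-hydroxy-3,6-dimethyl-2H-pyran-2-one is taken as a catalogue compound.

**Step 1**
Reactants: 1 1-(2,4,6-trihydroxyphenyl)ethan-1-one; 2 1-bromo-3-methylbut-2-ene (prenyl bromide)
Product: 3 1-[2,4,6-trihydroxy-3-(3-methylbut-2-en-1-yl)phenyl]ethan-1-one
Conditions: 2 (0.9 equiv), 10% aq. KOH, 0 °C to rt
Reagents that add atoms: none
Why: Phenoxide C-alkylation (SN2) of the phloroglucinolate, whose ring carbons are the soft nucleophilic sites in water; the two free ring positions of 1 are equivalent, a deficit of 2 should limit a second prenylation, and no stereocentre is formed.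

**Step 2**
Reactants: 4 4-hydroxy-3,6-dimethyl-2H-pyran-2-one; 5 3-methylbut-2-en-1-yl acetate (prenyl acetate)
Product: 6 (3S)-3,6-dimethyl-3-(3-methylbut-2-en-1-yl)-2H-pyran-2,4(3H)-dione
Conditions: [Pd(C3H5)Cl]2 (2.5 mol %), N,N'-[(1R,2R)-cyclohexane-1,2-diyl]bis[2-(diphenylphosphanyl)benzamide] (7.5 mol %), 1,1,3,3-tetramethylguanidine (TMG, 1.1 equiv), toluene, 0 °C
Reagents that add atoms: none
Why: Tsuji–Trost asymmetric allylic alkylation: zerovalent palladium ionises 5 to a π-prenyl complex of divalent palladium, which the guanidinium enolate of 4 should attack through C3 at the unsubstituted allyl terminus (linear prenyl; O-allylation is reversible under the catalyst), while the chiral pocket of the diphosphine differentiates the enantiotopic faces of the planar enolate to set the quaternary centre as (S); the mirror-image ligand is held ready should the sense prove opposite.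

**Step 3**
Reactants: 6 (3S)-3,6-dimethyl-3-(3-methylbut-2-en-1-yl)-2H-pyran-2,4(3H)-dione; 7 phenyl acetate; 8 N,N-dimethylmethyleneiminium iodide; 3 1-[2,4,6-trihydroxy-3-(3-methylbut-2-en-1-yl)phenyl]ethan-1-one
Product: 14 (4R)-2-acetyl-6-{[3-acetyl-2,4,6-trihydroxy-5-(3-methylbut-2-en-1-yl)phenyl]methyl}-3,5-dihydroxy-4-methyl-4-(3-methylbut-2-en-1-yl)cyclohexa-2,5-dien-1-one (CNP0192978.1), via triketo phenyl ester 9 (not isolated), via acylketene 10 (not isolated), via trione 11 (not isolated), via Mannich base 12 (not isolated), via methylidene trione 13 (not isolated)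
Conditions: one pot: 7 (2.1 equiv), LiN(SiMe3)2 (2.1 equiv), THF, −78 °C; 6 (1.0 equiv), −78 °C to rt; 8 (1.0 equiv), 0 °C; 3 (1.0 equiv), 0 to 40 °C; aq. HCl work-up
Reagents that add atoms: none
Why: Proposed new method: the lithium enolate of 7 should add to the lactone carbonyl of 6, a vinylogous anhydride and the only carbonyl of 6 not tempered by enol-ether conjugation, and collapse of the adduct expels the β-diketone enolate to give ring-opened 9 (new bond C5–C6), whose β-keto ester is deprotonated by the second equivalent of enolate; on warming, this aryl β-keto ester enolate should lose phenoxide by E1cB to acylketene 10, and the diketone enolate carbon C2 then adds to the ketene carbon C1 (new bond C1–C2) to give the delocalised anion of 11, the closest known reaction types being the Fujimoto–Belleau-type addition of carbanions to enol lactones with recyclisation and the biomimetic Claisen cyclisation of 3,5,7-triketo esters to acylphloroglucinols. Ring A closes by a six-membered intramolecular C-acylation (Claisen mode, exo with respect to the ketene C=O); ring closure through the neighbouring enolate oxygen is not a dead end, because the enol lactone it would give is again a vinylogous anhydride that reopens, whereas the trione anion is the thermodynamic sink. C6 of 11 is then the only unsubstituted ring carbon and the most nucleophilic site in the flask, so 8 should give Mannich base 12, which on addition of 3 loses dimethylamine to methylidene trione 13 and is trapped at the single free aromatic carbon of the phenoxide of 3, a known Mannich-base (quinone-methide-type) way to methylene-bridged acylphloroglucinols. No stereocentre is formed: C4 carries no hydrogen and none of its four bonds is broken, so the configuration set in step 2 is carried into 14. The step needs Claisen instead of aldol ring closure and unsymmetrical instead of symmetrical bridging; the first is secured by the aryl ester (ketene formation while the acetyl ketone stays masked as the diketone enolate) and by quaternary C4, which blocks aromatisation, the second by converting all of 11 into 12 before 3 is added, and 3 never meets the amide base.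

**Compound list**
1 | 1-(2,4,6-trihydroxyphenyl)ethan-1-one | CC(=O)c1c(O)cc(O)cc1O | starting material
2 | 1-bromo-3-methylbut-2-ene | CC(C)=CCBr | starting material
3 | 1-[2,4,6-trihydroxy-3-(3-methylbut-2-en-1-yl)phenyl]ethan-1-one | CC(=O)c1c(O)cc(O)c(CC=C(C)C)c1O | intermediate
4 | 4-hydroxy-3,6-dimethyl-2H-pyran-2-one | CC1=CC(O)=C(C)C(=O)O1 | starting material
5 | 3-methylbut-2-en-1-yl acetate | CC(=O)OCC=C(C)C | starting material
6 | (3S)-3,6-dimethyl-3-(3-methylbut-2-en-1-yl)-2H-pyran-2,4(3H)-dione | CC1=CC(=O)[C@](C)(CC=C(C)C)C(=O)O1 | intermediate
7 | phenyl acetate | CC(=O)Oc1ccccc1 | starting material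
8 | N,N-dimethylmethyleneiminium iodide | C=[N+](C)C.[I-] | starting material
9 | phenyl (4S)-4-methyl-4-(3-methylbut-2-en-1-yl)-3,5,7-trioxooctanoate | CC(=O)CC(=O)[C@](C)(CC=C(C)C)C(=O)CC(=O)Oc1ccccc1 | intermediate
10 | (4S)-4-methyl-4-(3-methylbut-2-en-1-yl)oct-1-ene-1,3,5,7-tetrone (acylketene) | CC(=O)CC(=O)[C@](C)(CC=C(C)C)C(=O)C=C=O | intermediate
11 | (4R)-2-acetyl-3,5-dihydroxy-4-methyl-4-(3-methylbut-2-en-1-yl)cyclohexa-2,5-dien-1-one | CC(=O)C1=C(O)[C@](C)(CC=C(C)C)C(O)=CC1=O | intermediate
12 | (4R)-2-acetyl-6-[(dimethylamino)methyl]-3,5-dihydroxy-4-methyl-4-(3-methylbut-2-en-1-yl)cyclohexa-2,5-dien-1-one | CC(=O)C1=C(O)[C@](C)(CC=C(C)C)C(O)=C(CN(C)C)C1=O | intermediate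
13 | (4S)-2-acetyl-3-hydroxy-4-methyl-6-methylidene-4-(3-methylbut-2-en-1-yl)cyclohex-2-ene-1,5-dione | CC(=O)C1=C(O)[C@](C)(CC=C(C)C)C(=O)C(=C)C1=O | intermediate
14 | (4R)-2-acetyl-6-{[3-acetyl-2,4,6-trihydroxy-5-(3-methylbut-2-en-1-yl)phenyl]methyl}-3,5-dihydroxy-4-methyl-4-(3-methylbut-2-en-1-yl)cyclohexa-2,5-dien-1-one (CNP0192978.1) | CC(=O)C1=C(O)[C@](C)(CC=C(C)C)C(O)=C(Cc2c(O)c(CC=C(C)C)c(O)c(C(C)=O)c2O)C1=O | target

**Step count and risks**
Total step count: 3
Longest linear sequence: 2 steps (step 2 then step 3, or step 1 then step 3)

Steps most likely to fail: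

Step 3 (proposed new method). The first C–C bond formation is the weak point. Proton transfer from the ring methyl group of 6 to the ester enolate, or fragmentation of the aryl ester enolate to ketene before it has added, would compete with addition to the hindered lactone carbonyl. Later, ring closure through oxygen or base-induced scrambling of the methylene bridge towards symmetrical dimers could also intervene. The fallback uses known chemistry and makes the bonds one at a time. It sets out from 6. Methanolysis of the vinylogous anhydride (MeOH, cat. Et3N, 0 °C) should give methyl (2S)-2-methyl-2-(3-methylbut-2-en-1-yl)-3,5-dioxohexanoate F1. Soft-enolisation C-acetylation of its β-diketone (MgCl2, pyridine, acetyl chloride, CH2Cl2) should give methyl (2S)-4-acetyl-2-methyl-2-(3-methylbut-2-en-1-yl)-3,5-dioxohexanoate F2. Dieckmann cyclisation (LiN(SiMe3)2, THF, −78 °C to rt) has only one outcome because the two acetyl groups are equivalent, and it comes back to the route at 11, now isolated. Compound 11 is then aminomethylated with 8 and coupled with 3 in a separate flask, passing through 12 and 13 to 14.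

Step 2. Insufficient discrimination of the enantiotopic faces of the flat pyranone enolate, or attack at the substituted allyl terminus (reverse prenylation), may erode the purity of 6. The fallback sets out from 4 and 5. The same C3-prenylation is run with an achiral catalyst (Pd(PPh3)4, DBU, toluene, 50 °C), a documented racemic reaction of 4-hydroxy-6-methylpyran-2-ones, to give racemic 3,6-dimethyl-3-(3-methylbut-2-en-1-yl)-2H-pyran-2,4(3H)-dione F3. The enantiomers are separated by preparative chromatography on a chiral stationary phase. The (S)-enantiomer is 6, where the route resumes; the (R)-enantiomer, (3R)-3,6-dimethyl-3-(3-methylbut-2-en-1-yl)-2H-pyran-2,4(3H)-dione F4, is discarded.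

Step 1. Over-alkylation (a second C-prenylation or geminal, dearomatising prenylation) and O-alkylation compete with mono-C-prenylation of the ambident phenoxide. The fallback sets out from 1 and 2. Selective O-alkylation of the non-chelated 4-hydroxyl (K2CO3, acetone, reflux) should give 1-[2,6-dihydroxy-4-[(3-methylbut-2-en-1-yl)oxy]phenyl]ethan-1-one F5. A clay-promoted 1,3-shift of the prenyl group from oxygen to the adjacent ring carbon (montmorillonite K10, CH2Cl2, 0 °C) then comes back to the route at 3.

**Further compounds**
F1 | step 3 | methyl (2S)-2-methyl-2-(3-methylbut-2-en-1-yl)-3,5-dioxohexanoate | CC(=O)CC(=O)[C@](C)(CC=C(C)C)C(=O)OC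
F2 | step 3 | methyl (2S)-4-acetyl-2-methyl-2-(3-methylbut-2-en-1-yl)-3,5-dioxohexanoate | CC(=O)C(C(C)=O)C(=O)[C@](C)(CC=C(C)C)C(=O)OC
F3 | step 2 | racemic 3,6-dimethyl-3-(3-methylbut-2-en-1-yl)-2H-pyran-2,4(3H)-dione | CC1=CC(=O)C(C)(CC=C(C)C)C(=O)O1
F4 | step 2 | (3R)-3,6-dimethyl-3-(3-methylbut-2-en-1-yl)-2H-pyran-2,4(3H)-dione | CC1=CC(=O)[C@@](C)(CC=C(C)C)C(=O)O1
F5 | step 1 | 1-[2,6-dihydroxy-4-[(3-methylbut-2-en-1-yl)oxy]phenyl]ethan-1-one | CC(=O)c1c(O)cc(OCC=C(C)C)cc1O
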